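Ring A is cut at C1–C10 and C3=C4 (eudesmane numbering), leaving ring B as (R)-carvone. The key step exploits that quaternary C10 lies next to a removable C9 carbonyl in ring B and that C3=C4 of ring A is a ring alkene. A regiodefined C10 enolate, shielded on one face by its C5 isopropenyl group (set trans to C7 by cuprate addition), is C-alkylated by 4-iodobut-1-ene (C1–C10) and closed in the same flask by ring-closing metathesis (C3=C4), giving the trans-decalin. The precursor is a monocyclic silyl enol ether. The C9 oxygen is then removed, C7 is inverted through its methyl ketone, and acrylate, C15 oxygen and coumarate follow.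

Key step: step 2

Remark: eudesmane numbering is used throughout (ring A = C1–C5, C10; ring B = C5–C10; C11–C13 = acrylate unit; C14 = angular methyl; C15 = oxygenated carbon on C4).

Step 1
Reactants: 1 (R)-carvone; 2 isopropenylmagnesium bromide
Product: 3 trimethyl{[(3S,5R)-2-methyl-3,5-di(prop-1-en-2-yl)cyclohex-1-en-1-yl]oxy}silane
Conditions: CuBr·SMe2 (10 mol %), Me3SiCl, THF, −78 °C; Et3N, pentane work-up
Reagents that add atoms: chlorotrimethylsilane, C[Si](C)(C)Cl
Why: Copper-catalysed conjugate addition of the Grignard reagent should deliver the isopropenyl group axially to C5, anti to the C7 isopropenyl group of the enone half-chair (C5 set trans to C7), and silylation traps the C9–C10 enolate regiospecifically.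

Step 2
Reactants: 3 trimethyl{[(3S,5R)-2-methyl-3,5-di(prop-1-en-2-yl)cyclohex-1-en-1-yl]oxy}silane; 4 4-iodobut-1-ene
Product: 7 (3R,4aS,8aS)-5,8a-dimethyl-3-(prop-1-en-2-yl)-3,4,4a,7,8,8a-hexahydronaphthalen-1(2H)-one, via lithium enolate 5 (not isolated), via butenyl ketone 6 (not isolated)
Conditions: MeLi, THF, 0 °C; 4, DMPU, −78 → 23 °C; AcOH (to neutralise); second-generation Hoveyda–Grubbs catalyst (5 mol %), PhMe, 60 °C, same flask
Reagents that add atoms: none
Why: MeLi cleaves the O–Si bond of 3 to give lithium enolate 5 with the C9=C10 double bond fixed, and SN2 attack of C10 on the primary iodide 4 forms C1–C10; the Ru alkylidene formed at the monosubstituted butenyl alkene of 6 then engages the adjacent 1,1-disubstituted C5 isopropenyl group and expels ethene, which forms C3=C4. The closest known reaction types are the regiospecific alkylation of a lithium enolate released from a silyl enol ether and ring-closing olefin metathesis, run here in one flask. Ring A closes as a six-membered carbocycle by metathesis between C3 and C4, giving an endocyclic trisubstituted alkene. The new quaternary centre C10 is controlled by the neighbouring C5 isopropenyl group, which is trans to the C7 group and therefore axial in the enolate half-chair, so the electrophile should enter on the opposite face and place C1 trans to C4 (trans ring fusion after closure). The step needs C- over O-alkylation and substitution over elimination, which the lithium counter-ion, the soft iodide leaving group and DMPU favour, and it needs six-membered closure to beat metathesis at the distant C7 isopropenyl group, which ring size secures.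

Step 3
Reactants: 7 (3R,4aS,8aS)-5,8a-dimethyl-3-(prop-1-en-2-yl)-3,4,4a,7,8,8a-hexahydronaphthalen-1(2H)-one
Product: 9 (2S,4aR,8aR)-4a,8-dimethyl-2-(prop-1-en-2-yl)-1,2,3,4,4a,5,6,8a-octahydronaphthalene, via hydrazone 8 (not isolated)
Conditions: N2H4·H2O, KOH, diethylene glycol, 130 °C then 200 °C
Reagents that add atoms: none
Why: Wolff–Kishner reduction (Huang-Minlon conditions) should turn the hindered C9 ketone into CH2 through hydrazone 8 without touching the unactivated alkenes or any stereocentre.

Step 4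
Reactants: 9 (2S,4aR,8aR)-4a,8-dimethyl-2-(prop-1-en-2-yl)-1,2,3,4,4a,5,6,8a-octahydronaphthalene
Product: 12 1-[(2R,4aR,8aR)-4a,8-dimethyl-1,2,3,4,4a,5,6,8a-octahydronaphthalen-2-yl]ethan-1-one, via diol 10 (not isolated), via axial ketone 11 (not isolated)
Conditions: OsO4 (1 mol %), (DHQD)2PHAL (2 mol %), NMO, acetone/H2O, 0 °C; aqueous Na2SO3 work-up; crude diol, NaIO4, THF/H2O, 23 °C; then NaOMe, MeOH, 23 °C
Reagents that add atoms: 4-methylmorpholine N-oxide, C[N+]1([O-])CCOCC1; water, O
Why: Ligand-accelerated Os-catalysed dihydroxylation should prefer the 1,1-disubstituted isopropenyl alkene over the hindered endocyclic trisubstituted C3=C4 (as with limonene), periodate (Malaprade) cleavage gives the axial C7 methyl ketone, and methoxide-mediated enolisation should equilibrate C7 to the equatorial epimer, which inverts C7 under thermodynamic control.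

Step 5
Reactants: 12 1-[(2R,4aR,8aR)-4a,8-dimethyl-1,2,3,4,4a,5,6,8a-octahydronaphthalen-2-yl]ethan-1-one
Product: 13 1-[(2R,4aR,8aR)-4a,8-dimethyl-1,2,3,4,4a,5,6,8a-octahydronaphthalen-2-yl]ethenyl trifluoromethanesulfonate
Conditions: KN(SiMe3)2, THF, −78 °C; then PhNTf2, −78 → 0 °C
Reagents that add atoms: N-phenylbis(trifluoromethanesulfonimide), O=S(=O)(N(c1ccccc1)S(=O)(=O)C(F)(F)F)C(F)(F)F
Why: Kinetic deprotonation of the methyl group by the bulky amide base at −78 °C and O-sulfonylation of the enolate should give the terminal enol triflate without enolisation towards C7.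

Step 6
Reactants: 13 1-[(2R,4aR,8aR)-4a,8-dimethyl-1,2,3,4,4a,5,6,8a-octahydronaphthalen-2-yl]ethenyl trifluoromethanesulfonate
Product: 14 methyl 2-[(2R,4aR,8aR)-4a,8-dimethyl-1,2,3,4,4a,5,6,8a-octahydronaphthalen-2-yl]prop-2-enoate
Conditions: Pd(OAc)2 (5 mol %), PPh3 (10 mol %), CO (1 atm), MeOH, Et3N, DMF, 60 °C
Reagents that add atoms: carbon monoxide, [C-]#[O+]; methanol, CO
Why: Pd-catalysed alkoxycarbonylation of the alkenyl triflate (oxidative addition, CO insertion, methanolysis) should give the α-substituted acrylate with all stereocentres retained.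

Step 7
Reactants: 14 methyl 2-[(2R,4aR,8aR)-4a,8-dimethyl-1,2,3,4,4a,5,6,8a-octahydronaphthalen-2-yl]prop-2-enoate
Product: 15 methyl 2-[(2R,4aR,8aR)-8-(hydroxymethyl)-4a-methyl-1,2,3,4,4a,5,6,8a-octahydronaphthalen-2-yl]prop-2-enoate
Conditions: SeO2 (20 mol %), t-BuOOH, CH2Cl2, 0 → 23 °C
Reagents that add atoms: tert-butyl hydroperoxide, CC(C)(C)OO
Why: Riley allylic oxidation (ene reaction then [2,3]-sigmatropic shift) should occur at the methyl group on the more substituted alkene carbon C4, the alternative position C5 being a hindered ring-fusion methine (compare α-pinene to myrtenol), while the electron-poor acrylate alkene is inert.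

Step 8
Reactants: 15 methyl 2-[(2R,4aR,8aR)-8-(hydroxymethyl)-4a-methyl-1,2,3,4,4a,5,6,8a-octahydronaphthalen-2-yl]prop-2-enoate; 16 (E)-4-hydroxycinnamic acid
Product: 17 methyl 2-[(2R,4aR,8aR)-8-({[(2E)-3-(4-hydroxyphenyl)prop-2-enoyl]oxy}methyl)-4a-methyl-1,2,3,4,4a,5,6,8a-octahydronaphthalen-2-yl]prop-2-enoate
Conditions: PPh3, DIAD, THF, 0 → 23 °C
Reagents that add atoms: none
Why: Mitsunobu esterification should activate the primary allylic alcohol for SN2 displacement by the carboxylate of 16, the carboxylic acid being far more acidic than the phenol so that no protecting group is needed, and the (E)-alkene and all stereocentres are untouched.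

Compound list
1 | (R)-carvone, (5R)-2-methyl-5-(prop-1-en-2-yl)cyclohex-2-en-1-one | CC1=CC[C@H](CC1=O)C(C)=C | starting material
2 | isopropenylmagnesium bromide (prop-1-en-2-ylmagnesium bromide) | C=C(C)[Mg]Br | starting material
3 | trimethyl{[(3S,5R)-2-methyl-3,5-di(prop-1-en-2-yl)cyclohex-1-en-1-yl]oxy}silane (isopropenyl groups trans) | C[Si](C)(C)OC1=C(C)[C@H](C(C)=C)C[C@@H](C(C)=C)C1 | intermediate
4 | 4-iodobut-1-ene | C=CCCI | starting material
5 | lithium (3S,5R)-2-methyl-3,5-di(prop-1-en-2-yl)cyclohex-1-en-1-olate | [Li+].[O-]C1=C(C)[C@H](C(C)=C)C[C@@H](C(C)=C)C1 | intermediate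
6 | (2S,3S,5R)-2-(but-3-en-1-yl)-2-methyl-3,5-di(prop-1-en-2-yl)cyclohexan-1-one (butenyl trans to the C3 isopropenyl group) | O=C1C[C@H](C(C)=C)C[C@@H](C(C)=C)[C@]1(C)CCC=C | intermediate
7 | (3R,4aS,8aS)-5,8a-dimethyl-3-(prop-1-en-2-yl)-3,4,4a,7,8,8a-hexahydronaphthalen-1(2H)-one (trans-fused, isopropenyl axial) | O=C1C[C@H](C(C)=C)C[C@H]2C(C)=CCC[C@]12C | intermediate
8 | hydrazone of 7, [(3R,4aS,8aS)-5,8a-dimethyl-3-(prop-1-en-2-yl)-3,4,4a,7,8,8a-hexahydronaphthalen-1(2H)-ylidene]hydrazine | NN=C1C[C@H](C(C)=C)C[C@H]2C(C)=CCC[C@]12C | intermediate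
9 | (2S,4aR,8aR)-4a,8-dimethyl-2-(prop-1-en-2-yl)-1,2,3,4,4a,5,6,8a-octahydronaphthalene (7-epi-α-selinene) | C1C[C@H](C(C)=C)C[C@H]2C(C)=CCC[C@]12C | intermediate
10 | 2-[(2S,4aR,8aR)-4a,8-dimethyl-1,2,3,4,4a,5,6,8a-octahydronaphthalen-2-yl]propane-1,2-diol (carbinol configuration not defined) | C1C[C@H](C(C)(O)CO)C[C@H]2C(C)=CCC[C@]12C | intermediate
11 | 1-[(2S,4aR,8aR)-4a,8-dimethyl-1,2,3,4,4a,5,6,8a-octahydronaphthalen-2-yl]ethan-1-one (acetyl axial) | C1C[C@H](C(C)=O)C[C@H]2C(C)=CCC[C@]12C | intermediate
12 | 1-[(2R,4aR,8aR)-4a,8-dimethyl-1,2,3,4,4a,5,6,8a-octahydronaphthalen-2-yl]ethan-1-one (acetyl equatorial) | C1C[C@@H](C(C)=O)C[C@H]2C(C)=CCC[C@]12C | intermediate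
13 | 1-[(2R,4aR,8aR)-4a,8-dimethyl-1,2,3,4,4a,5,6,8a-octahydronaphthalen-2-yl]ethenyl trifluoromethanesulfonate | C1C[C@@H](C(=C)OS(=O)(=O)C(F)(F)F)C[C@H]2C(C)=CCC[C@]12C | intermediate
14 | methyl 2-[(2R,4aR,8aR)-4a,8-dimethyl-1,2,3,4,4a,5,6,8a-octahydronaphthalen-2-yl]prop-2-enoate | C1C[C@@H](C(=C)C(=O)OC)C[C@H]2C(C)=CCC[C@]12C | intermediate
15 | methyl 2-[(2R,4aR,8aR)-8-(hydroxymethyl)-4a-methyl-1,2,3,4,4a,5,6,8a-octahydronaphthalen-2-yl]prop-2-enoate | C1C[C@@H](C(=C)C(=O)OC)C[C@H]2C(CO)=CCC[C@]12C | intermediate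
16 | (E)-4-hydroxycinnamic acid (p-coumaric acid) | OC(=O)/C=C/c1ccc(O)cc1 | starting material
17 | methyl 2-[(2R,4aR,8aR)-8-({[(2E)-3-(4-hydroxyphenyl)prop-2-enoyl]oxy}methyl)-4a-methyl-1,2,3,4,4a,5,6,8a-octahydronaphthalen-2-yl]prop-2-enoate | C=C(C(=O)OC)[C@@H]1CC[C@@]2(C)CCC=C(COC(=O)/C=C/c3ccc(O)cc3)[C@@H]2C1 | target

Total step count: 8. Longest linear sequence: 8 steps (1 to 17).

Steps most likely to fail

Step 2. The tetrasubstituted enolate may react only sluggishly with the homoallylic iodide, may act as a base and cause loss of HI from 4, or may alkylate on oxygen; DMPU and iodide may also slow the metathesis catalyst. The fallback sets out from 3 and returns at 6. MeLi followed by allyl bromide should give (2S,3S,5R)-2-methyl-2-(prop-2-en-1-yl)-3,5-di(prop-1-en-2-yl)cyclohexan-1-one F1. Aldehyde-selective Wacker oxidation of its monosubstituted alkene (PdCl2(PhCN)2, CuCl2, AgNO2, O2, t-BuOH/MeNO2), to which the 1,1-disubstituted isopropenyl groups are inert, should give 3-[(1S,2S,4R)-1-methyl-6-oxo-2,4-di(prop-1-en-2-yl)cyclohexyl]propanal F2. Wittig methylenation (Ph3P=CH2) at the aldehyde, sparing the hindered ketone, then gives 6, which is isolated and closed to 7 with second-generation Hoveyda–Grubbs catalyst in CH2Cl2.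

Step 7. The allylic oxidation may attack C2 or C5 instead of the methyl group, or run on to the aldehyde. The fallback sets out from 14 and returns at 15. m-CPBA should epoxidise the electron-rich C3=C4 alkene and leave the acrylate, giving the 3,4-epoxide of 14 F5. Me3SiOTf/DBU-mediated epoxide-to-allylic-ether isomerisation with loss of a C15 proton, followed by mild desilylation, should give the C3 alcohol with an exocyclic C4=C15 alkene F6. Ph3SiOReO3-catalysed 1,3-transposition of this allylic alcohol should then give the more stable primary alcohol with the trisubstituted C3=C4 alkene, 15.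

Step 4. The dihydroxylation may lack site selectivity and attack C3=C4, and the epimerisation at C7 may stop short of completion. The fallback sets out from 9 and returns at 11. m-CPBA (1 equiv) should epoxidise the trisubstituted C3=C4 alkene in preference to the isopropenyl group, giving the 3,4-epoxide of 9 F3. Ozonolysis (O3, CH2Cl2/MeOH, −78 °C; Me2S) of the remaining isopropenyl alkene should give the 3,4-epoxide of 11 F4. Deoxygenation of the epoxide (NaI, Zn, AcOH/NaOAc) restores C3=C4 and gives 11, which is epimerised to 12 with NaOMe as in the route.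

Further compounds
F1 | step 2 | (2S,3S,5R)-2-methyl-2-(prop-2-en-1-yl)-3,5-di(prop-1-en-2-yl)cyclohexan-1-one | O=C1C[C@H](C(C)=C)C[C@@H](C(C)=C)[C@]1(C)CC=C
F2 | step 2 | 3-[(1S,2S,4R)-1-methyl-6-oxo-2,4-di(prop-1-en-2-yl)cyclohexyl]propanal | O=C1C[C@H](C(C)=C)C[C@@H](C(C)=C)[C@]1(C)CCC=O
F3 | step 4 | 3,4-epoxide of 9 (eudesmane numbering; epoxide face not defined) | C1C[C@H](C(C)=C)C[C@H]2C3(C)OC3CC[C@]12C
F4 | step 4 | 3,4-epoxide of 11 (eudesmane numbering; epoxide face not defined) | C1C[C@H](C(C)=O)C[C@H]2C3(C)OC3CC[C@]12C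
F5 | step 7 | 3,4-epoxide of 14 (eudesmane numbering; epoxide face not defined) | C1C[C@@H](C(=C)C(=O)OC)C[C@H]2C3(C)OC3CC[C@]12C
F6 | step 7 | methyl 2-(7-hydroxy-4a-methyl-8-methylidenedecahydronaphthalen-2-yl)prop-2-enoate, ring stereocentres as in 14, carbinol configuration not defined | C1C[C@@H](C(=C)C(=O)OC)C[C@H]2C(=C)C(O)CC[C@]12C
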